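## The problem

The target is a flavonolignan of the 2,3-dehydroisosilybin type. A 3,5,7-trihydroxychromen-4-one (rings A and C) carries at C2 an aryl ring B that is fused to a 1,4-dioxane (ring D), and ring D bears the guaiacyl ring E at Cα and a hydroxymethyl group at Cβ. The ring fusion has a fixed sense: the ring B oxygen para to C2 (O4') is bound to Cα and the meta oxygen (O3') to Cβ, so the two aryl ether bonds must be made one after the other from catechol oxygens that can be told apart. The only stereocenters are Cα and Cβ, both R and trans on ring D. They are remote from the flat flavonol, which can control neither, but each can control the other once one C–O bond is in place, so one reagent-controlled event can serve both. Cα is the weak point: it is a benzylic aryl ether whose aryl group has a para oxygen, so acid can ionise the Cα–O bond and, once the ring E phenol is free, base can open it through a quinone methide; either event erodes the trans relation. The 3-hydroxy enone of ring C and the five free hydroxyls make the final compound sensitive to oxidants and base, so the C3 oxygen and the free phenols should appear late. The feature that allows a short synthesis is ring A: C5 and C7 carry oxygen and C8a carries O1, so ring A is phloroglucinol, whose three CH carbons and three hydroxyls are equivalent. C4a can therefore be any of its ring carbons and O1 either neighbouring hydroxyl, and the C4–C4a and O1–C2 bonds of ring C can be formed on the unprotected triol with no regiochemical question.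

## Retrosynthesis

**Unveiling (21 from 20).** The four O–benzyl bonds (O5, O7, the ring E phenol and the primary alcohol) are cut last. Benzyl is chosen throughout because it tolerates base, hydride, dioxirane and a short period at high temperature, and because one neutral hydrogenolysis removes all four. The forward step must not break the benzylic Cα–O bond of ring D.

**C3–O (20 from 18 through epoxide 19, and 18 from 17).** The C3 hydroxyl is cut next, back to the flavone C2=C3 bond. Carrying the oxygen through ring formation would need an α-oxygenated ketoester and would expose a flavonol enol to 240 °C. Adding it afterwards uses the only nucleophilic alkene in the molecule. Dimethyldioxirane oxidises free phenols, so O5 and O7 are capped first (18 from 17) with the same benzyl groups that leave at the end.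

**Ring C (17 from 13 and 14).** The C4–C4a and O1–C2 bonds are cut together, giving the aroylacetate 13 and phloroglucinol 14. The neighbouring cuts are less attractive. A Baker–Venkataraman disconnection at C3–C4 needs a ring A acetophenone with two of three hydroxyls protected. An oxidative chalcone closure is known to drift towards aurones when the 6' position carries oxygen, as ring A requires here. The chosen cut removes ring A as a commercial, unprotected, symmetric triol and leaves 13, which already holds rings B, D and E and both stereocenters. The forward reaction must acylate carbon, not oxygen, must give the chromone and not the coumarin, and must spare ring D.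

**Ketoester chain (13 from 9 and 10, and 9 from 8).** The bond between the future C2 and C3 is cut to acid 9 and potassium ethyl malonate 10; acid 9 comes from aldehyde 8 by oxidation. The two-carbon extension of an activated acid by a magnesium malonate is neutral and leaves the acid-labile Cα–O bond alone. A Claisen condensation of a methyl ketone would need two further steps to make that ketone.

**O3'–Cβ (8 from 7).** Ring D is opened at the non-benzylic aryl ether. Closing this bond last allows an SN2 displacement at Cβ, which is stereospecific. The alternative, closing the benzylic O4'–Cα bond last, would leave the trans relation to thermodynamics. Precursor 7 is an open-chain phenol and secondary alcohol, and the primary oxygen already carries its final benzyl group, so only one alcohol can react. The forward step must invert Cβ.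

**O4'–Cα (7 from 5 and 6).** The benzylic aryl ether is cut to the trans-epoxide 5 and 3,4-dihydroxybenzaldehyde 6. Both partners direct themselves: the 4-hydroxyl of 6, para to the formyl group, is the more acidic and ionises first, and the benzylic carbon of 5 is the more electrophilic. The forward step must be an SN2 opening with inversion and must not ionise.

**Stereochemistry and starting material (5 from 4, 4 from 3, 3 from 2, 2 from 1).** Epoxide 5 is the benzyl ether of epoxy alcohol 4, which comes from the E-allylic alcohol 3 by Sharpless epoxidation. Both carbons of the epoxide are later inverted once (Cα in the opening, Cβ in the ring closure), so the (2S,3S)-epoxide maps onto the (αR,βR) trans ring. Alcohol 3 comes from ferulic acid 1 by double benzylation (2) and ester reduction. One catalytic asymmetric step thus sets both stereocenters.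

## Roads not taken

**Alternative 1:** The cut is O4'–Cα of ring D, made by oxidation rather than substitution. The precursor is the open-chain aryl ether A2, in which Cβ is already set and Cα is a plain CH2 group. Constant-current electrolysis at a graphite anode (Bu4NBF4, hexafluoroisopropanol–dichloromethane) would oxidise ring E to the para-quinone methide A3. The ring B phenol O4' would add to its methide carbon (6-exo-trig) to give the trans-benzodioxane ester A1. The merits are real: only one stereocenter has to be made, Cα needs no leaving group, and no para-alkoxyaryl epoxide is handled. In these respects it is better than the chosen plan, whose two weakest preparative steps are the epoxidation and the benzylic opening. The weak points are these. The trans relation rests on substrate-controlled addition to a planar intermediate, not on a stereospecific mechanism. The product A1 keeps a free, oxidisable guaiacol next to a newly made benzylic ether, so it can re-enter the quinone methide manifold. Neither the silyl ether nor the free phenol of A1 suits a phenolic melt at 240 °C, so protecting groups would have to be exchanged and the ester advanced to the ketoester before ring C can be built. Against this the chosen plan sets two stereospecific displacements from one Sharpless epoxide and a benzodioxane that arrives in the protecting-group pattern needed for ring C.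

**Alternative 2:** The cut is O3'–Cβ, as in the chosen route, but made by an epoxide relay. In the terminal epoxide A5, K2CO3 would ionise the ring B phenol O3', which opens the epoxide at its internal carbon (6-exo-tet, inversion). This closes ring D and releases the hydroxymethyl group of the trans-benzodioxane aldehyde A4. The closure is basic, stereospecific and of the same type as the classical catechol–epichlorohydrin route to 2-hydroxymethylbenzodioxanes. It is probably more robust than the redox condensation used for the same bond in the chosen route, and it makes no phosphine oxide. Its costs lie around it. A5 needs the primary hydroxyl of a diol activated in the presence of a free phenol, which means extra protection steps. The released alcohol must then be benzylated. The methoxymethyl ether on ring E would not survive the later melt and would have to be exchanged. The stereochemical logic is equal to the chosen plan (same epoxide, same two inversions). The chosen plan sets against the sturdier closure a saving of two to three steps, because one benzyl ether both blocks the primary oxygen and serves as the final protecting group.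

**Alternative 3:** The cuts are C4a–C4 and C4–C3. PdCl2(PPh3)2 and Et3N under carbon monoxide A9 would join the ring A iodide A7 and the benzodioxane alkyne A8 to the alkynone A6. A8 is one homologation step away from aldehyde 8. No ring closes in this step; one ortho benzyl ether would then have to be removed selectively and the phenol closed 6-endo-dig, which would arrive at 18. The merit is mildness: nothing is heated above about 60 °C, so the benzodioxane is never at thermal risk, and the union is convergent. In this respect it is better than the chosen plan. The weak points are the iodide A7, which is electron-rich and flanked by two ortho substituents, so oxidative addition and CO insertion are slow and direct alkynylation without CO competes. The later cyclisation has a known 5-exo-dig leak to aurones. Ring A must also be made, tri-protected and partly deprotected again. The chosen plan sets against the thermal risk a single step that forms both bonds and the ring from an unprotected, symmetric triol, and it keeps a low-temperature fallback in reserve.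

Key step: step 9

Remarks: Cα is the ring D carbon bearing ring E and Cβ the one bearing the CH2O group; O4' and O3' are the ring B oxygens para and meta to the flavone C2. BD stands for the group (2R,3R)-2-[4-(benzyloxy)-3-methoxyphenyl]-3-[(benzyloxy)methyl]-2,3-dihydro-1,4-benzodioxin-6-yl. Assumption: the flavone epoxide 19 forms as a mixture of two diastereomers at C2/C3 and the half ester 12 is unassigned at its malonate carbon; both centers vanish in the next event.

## Route

Step 1
Reactants: 1 ferulic acid
Product: 2 benzyl (E)-3-[4-(benzyloxy)-3-methoxyphenyl]prop-2-enoate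
Conditions: BnBr (2.3 equiv), K2CO3 (3 equiv), DMF, 60 °C
Reagents that add atoms: benzyl bromide, BrCc1ccccc1
Why: Williamson-type alkylation of the carboxylate and the phenoxide in one operation; it installs the ring E benzyl ether for the whole route and gives an ester that a hydride reagent reduces directly, leaving the E alkene untouched.

Step 2
Reactants: 2 benzyl (E)-3-[4-(benzyloxy)-3-methoxyphenyl]prop-2-enoate
Product: 3 (E)-3-[4-(benzyloxy)-3-methoxyphenyl]prop-2-en-1-ol
Conditions: iBu2AlH (2.5 equiv), CH2Cl2, −78 to 0 °C; aqueous potassium sodium tartrate (KNaC4H4O6)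
Reagents that add atoms: none
Why: 1,2-Reduction of a cinnamate ester to the allylic alcohol by iBu2AlH is standard and does not touch the conjugated alkene or the aryl benzyl ether.

Step 3
Reactants: 3 (E)-3-[4-(benzyloxy)-3-methoxyphenyl]prop-2-en-1-ol
Product: 4 [(2S,3S)-3-[4-(benzyloxy)-3-methoxyphenyl]oxiran-2-yl]methanol
Conditions: Ti(OiPr)4 (0.1 equiv), L-(+)-diethyl tartrate (0.12 equiv), tBuOOH (2 equiv), 4 Å molecular sieves, CH2Cl2, −20 °C; then cold aqueous NaOH/NaCl
Reagents that add atoms: tert-butyl hydroperoxide, CC(C)(C)OO
Why: Sharpless asymmetric epoxidation; with the L-(+)-tartrate an (E)-3-arylallyl alcohol gives the (2S,3S)-epoxy alcohol, as cinnamyl alcohol does, which sets both future ring D centers by reagent control, and the catalytic low-temperature variant with basic work-up is chosen because the para-alkoxyaryl epoxide is acid-labile.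

Step 4
Reactants: 4 [(2S,3S)-3-[4-(benzyloxy)-3-methoxyphenyl]oxiran-2-yl]methanol
Product: 5 (2S,3S)-2-[4-(benzyloxy)-3-methoxyphenyl]-3-[(benzyloxy)methyl]oxirane
Conditions: NaH (1.2 equiv), BnBr (1.2 equiv), Bu4NI (cat.), THF, 0 °C to rt
Reagents that add atoms: benzyl bromide, BrCc1ccccc1
Why: Williamson benzylation of a glycidol alkoxide, routine for 3-arylglycidols; in THF with the bromide present, alkylation outruns Payne migration, and the ether blocks the primary oxygen so that only one alcohol exists after the opening.

Step 5
Reactants: 5 (2S,3S)-2-[4-(benzyloxy)-3-methoxyphenyl]-3-[(benzyloxy)methyl]oxirane; 6 3,4-dihydroxybenzaldehyde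
Product: 7 4-{[(1R,2S)-3-(benzyloxy)-1-[4-(benzyloxy)-3-methoxyphenyl]-2-hydroxypropyl]oxy}-3-hydroxybenzaldehyde
Conditions: 6 (3 equiv), K2CO3 (1.5 equiv), DMF, 70 °C, argon
Reagents that add atoms: none
Why: Base-mediated opening of a trans-3-arylglycidyl derivative by a phenoxide at the benzylic carbon, a known reaction type; with one base equivalent per molecule of 6 only the 4-oxygen (para to the formyl group) is ionised, and it attacks Cα in an SN2 fashion with inversion, giving Cα as R while the epoxide oxygen stays on Cβ as the (S)-alcohol.

Step 6
Reactants: 7 4-{[(1R,2S)-3-(benzyloxy)-1-[4-(benzyloxy)-3-methoxyphenyl]-2-hydroxypropyl]oxy}-3-hydroxybenzaldehyde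
Product: 8 (2R,3R)-2-[4-(benzyloxy)-3-methoxyphenyl]-3-[(benzyloxy)methyl]-2,3-dihydro-1,4-benzodioxine-6-carbaldehyde
Conditions: PPh3 (1.5 equiv), DIAD (1.5 equiv), THF (0.02 M), 0 °C to rt
Reagents that add atoms: none
Why: Intramolecular Mitsunobu etherification, a known way to close 1,4-benzodioxanes; the only alcohol is activated as its oxyphosphonium ion and displaced 6-exo-tet by the ring B phenoxide O3' with inversion, which makes Cβ R and the ring trans, while Cα is not touched.

Step 7
Reactants: 8 (2R,3R)-2-[4-(benzyloxy)-3-methoxyphenyl]-3-[(benzyloxy)methyl]-2,3-dihydro-1,4-benzodioxine-6-carbaldehyde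
Product: 9 (2R,3R)-2-[4-(benzyloxy)-3-methoxyphenyl]-3-[(benzyloxy)methyl]-2,3-dihydro-1,4-benzodioxine-6-carboxylic acid
Conditions: NaClO2, NaH2PO4, 2-methyl-2-butene (excess), tBuOH/THF/H2O, 0 °C to rt
Reagents that add atoms: sodium chlorite (NaClO2), [Na+].[O-]Cl=O
Why: Pinnick oxidation of an aryl aldehyde under buffered conditions; the alkene scavenger removes hypochlorous acid before it can chlorinate the electron-rich rings, and the benzyl ethers and ring D are inert.

Step 8
Reactants: 9 (2R,3R)-2-[4-(benzyloxy)-3-methoxyphenyl]-3-[(benzyloxy)methyl]-2,3-dihydro-1,4-benzodioxine-6-carboxylic acid; 10 potassium ethyl malonate (KO2CCH2CO2Et)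
Product: 13 ethyl 3-BD-3-oxopropanoate, via acyl imidazolide 11 (not isolated), via acylmalonic half ester 12 (not isolated)
Conditions: CDI, THF, rt; then 10, MgCl2, Et3N, MeCN, rt to 45 °C; cold 1 M HCl
Reagents that add atoms: none
Why: Masamune–Brooks chain extension; the acyl imidazolide is C-acylated by the magnesium-chelated malonate enolate and the resulting half ester loses CO2 on acidification, a neutral sequence that spares the Cα–O bond.

Step 9
Reactants: 13 ethyl 3-BD-3-oxopropanoate; 14 phloroglucinol
Product: 17 2-BD-5,7-dihydroxy-4H-chromen-4-one, via aroylketene 15 (not isolated), via hydroxyaryl diketone 16 (not isolated)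
Conditions: 14 (3 equiv), neat melt under argon, 240 °C (microwave or preheated metal bath), 5–10 min, ethanol and water allowed to distil off
Reagents that add atoms: none
Why: Above about 200 °C the β-ketoester 13 loses ethanol to give the aroylketene 15, which C-acylates phloroglucinol at one of its three equivalent CH carbons (an aryl ester formed by O-acylation can revert to the ketene), giving the 2-hydroxyaryl 1,3-diketone 16 and with it the C4–C4a bond. A flanking phenol then adds to the aryl ketone carbonyl (6-exo-trig) and the hemiketal loses water, which forms O1–C2 and closes ring C as the aromatic pyranone. The closest known reaction type is the thermal, acid-free condensation of phloroglucinol with aroylacetates to 5,7-dihydroxyflavones (Mentzer pyrone synthesis), which also runs in a microwave melt within minutes. No stereocenter is formed; Cα and Cβ lie outside the reacting array and keep their configuration as long as the Cα–O bond does not ionise, which the benzyl cap on the ring E phenol (no quinone methide) and the short heating time are meant to secure. The step needs C-acylation over O-acylation and chromone over coumarin: the absence of acid suppresses the Pechmann pathway, in which the arene attacks the ketone carbonyl, and the threefold symmetry of 14 removes any regiochemical question because every ring carbon has two ortho hydroxyls. Excess 14 serves as flux and keeps a second condensation on the same ring down, and the 5-hydroxyl ends hydrogen-bonded to the C4 carbonyl.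

Step 10
Reactants: 17 2-BD-5,7-dihydroxy-4H-chromen-4-one
Product: 18 5,7-bis(benzyloxy)-2-BD-4H-chromen-4-one
Conditions: BnBr (3 equiv), K2CO3 (4 equiv), DMF, 70 °C
Reagents that add atoms: benzyl bromide, BrCc1ccccc1
Why: Phenol O-alkylation as used for chrysin-type flavones; the 7-hydroxyl reacts first and the chelated 5-hydroxyl follows with excess bromide and heat, which removes the free phenols that dimethyldioxirane would oxidise.

Step 11
Reactants: 18 5,7-bis(benzyloxy)-2-BD-4H-chromen-4-one
Product: 20 5,7-bis(benzyloxy)-2-BD-3-hydroxy-4H-chromen-4-one, via flavone epoxide 19 (not isolated)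
Conditions: dimethyldioxirane (acetone solution, excess in portions), CH2Cl2, 0 °C to rt; evaporate; then p-TsOH·H2O (cat.), CH2Cl2, 0 °C
Reagents that add atoms: dimethyldioxirane, CC1(C)OO1
Why: Epoxidation of the flavone C2=C3 bond by dimethyldioxirane followed by acid-catalysed opening of the 2,3-epoxide to the C2 oxocarbenium ion and loss of the C3 proton is the established conversion of fully O-protected flavones into flavonols; both epoxide diastereomers give the same planar product, and the opening needs far less acid than ionisation at Cα.

Step 12
Reactants: 20 5,7-bis(benzyloxy)-2-BD-3-hydroxy-4H-chromen-4-one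
Product: 21 2-[(2R,3R)-2-(4-hydroxy-3-methoxyphenyl)-3-(hydroxymethyl)-2,3-dihydro-1,4-benzodioxin-6-yl]-3,5,7-trihydroxy-4H-chromen-4-one
Conditions: H2 (1 atm), Pd(OH)2 on carbon, THF/MeOH, rt, stopped when the last benzyl ether is gone
Reagents that add atoms: none
Why: Catalytic hydrogenolysis removes the three aryl benzyl ethers and the primary benzyl ether under neutral conditions; O-benzyl groups cleave faster than the secondary benzylic C–O bond within ring D, and the flavonol C2=C3 bond is part of an aromatic pyranone and resists hydrogenation.

## Compound list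

1 | ferulic acid, (E)-3-(4-hydroxy-3-methoxyphenyl)prop-2-enoic acid | COc1cc(/C=C/C(=O)O)ccc1O | starting material
2 | benzyl (E)-3-[4-(benzyloxy)-3-methoxyphenyl]prop-2-enoate | COc1cc(/C=C/C(=O)OCc2ccccc2)ccc1OCc1ccccc1 | intermediate
3 | (E)-3-[4-(benzyloxy)-3-methoxyphenyl]prop-2-en-1-ol | COc1cc(/C=C/CO)ccc1OCc1ccccc1 | intermediate
4 | [(2S,3S)-3-[4-(benzyloxy)-3-methoxyphenyl]oxiran-2-yl]methanol | COc1cc([C@@H]2O[C@H]2CO)ccc1OCc1ccccc1 | intermediate
5 | (2S,3S)-2-[4-(benzyloxy)-3-methoxyphenyl]-3-[(benzyloxy)methyl]oxirane | COc1cc([C@@H]2O[C@H]2COCc2ccccc2)ccc1OCc1ccccc1 | intermediate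
6 | 3,4-dihydroxybenzaldehyde | O=Cc1ccc(O)c(O)c1 | starting material
7 | 4-{[(1R,2S)-3-(benzyloxy)-1-[4-(benzyloxy)-3-methoxyphenyl]-2-hydroxypropyl]oxy}-3-hydroxybenzaldehyde | COc1cc([C@@H](Oc2ccc(C=O)cc2O)[C@@H](O)COCc2ccccc2)ccc1OCc1ccccc1 | intermediate
8 | (2R,3R)-2-[4-(benzyloxy)-3-methoxyphenyl]-3-[(benzyloxy)methyl]-2,3-dihydro-1,4-benzodioxine-6-carbaldehyde | COc1cc([C@H]2Oc3ccc(C=O)cc3O[C@@H]2COCc2ccccc2)ccc1OCc1ccccc1 | intermediate
9 | (2R,3R)-2-[4-(benzyloxy)-3-methoxyphenyl]-3-[(benzyloxy)methyl]-2,3-dihydro-1,4-benzodioxine-6-carboxylic acid | COc1cc([C@H]2Oc3ccc(C(=O)O)cc3O[C@@H]2COCc2ccccc2)ccc1OCc1ccccc1 | intermediate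
10 | potassium ethyl malonate (potassium 3-ethoxy-3-oxopropanoate) | CCOC(=O)CC(=O)[O-].[K+] | starting material
11 | BD-(1H-imidazol-1-yl)methanone, the acyl imidazolide of 9 | COc1cc([C@H]2Oc3ccc(C(=O)n4ccnc4)cc3O[C@@H]2COCc2ccccc2)ccc1OCc1ccccc1 | intermediate (not isolated)
12 | 2-(ethoxycarbonyl)-3-BD-3-oxopropanoic acid, formed as its magnesium chelate | COc1cc([C@H]2Oc3ccc(C(=O)C(C(=O)O)C(=O)OCC)cc3O[C@@H]2COCc2ccccc2)ccc1OCc1ccccc1 | intermediate (not isolated)
13 | ethyl 3-BD-3-oxopropanoate | COc1cc([C@H]2Oc3ccc(C(=O)CC(=O)OCC)cc3O[C@@H]2COCc2ccccc2)ccc1OCc1ccccc1 | intermediate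
14 | phloroglucinol (benzene-1,3,5-triol) | Oc1cc(O)cc(O)c1 | starting material
15 | 3-BD-3-oxoprop-1-en-1-one (aroylketene) | COc1cc([C@H]2Oc3ccc(C(=O)C=C=O)cc3O[C@@H]2COCc2ccccc2)ccc1OCc1ccccc1 | intermediate (not isolated)
16 | 1-BD-3-(2,4,6-trihydroxyphenyl)propane-1,3-dione | COc1cc([C@H]2Oc3ccc(C(=O)CC(=O)c4c(O)cc(O)cc4O)cc3O[C@@H]2COCc2ccccc2)ccc1OCc1ccccc1 | intermediate (not isolated)
17 | 2-BD-5,7-dihydroxy-4H-chromen-4-one | COc1cc([C@H]2Oc3ccc(-c4cc(=O)c5c(O)cc(O)cc5o4)cc3O[C@@H]2COCc2ccccc2)ccc1OCc1ccccc1 | intermediate
18 | 5,7-bis(benzyloxy)-2-BD-4H-chromen-4-one | COc1cc([C@H]2Oc3ccc(-c4cc(=O)c5c(OCc6ccccc6)cc(OCc6ccccc6)cc5o4)cc3O[C@@H]2COCc2ccccc2)ccc1OCc1ccccc1 | intermediate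
19 | 2,3-epoxide of 18 (2-BD-5,7-bis(benzyloxy)-2,3-epoxychroman-4-one, two diastereomers at C2/C3) | COc1cc([C@H]2Oc3ccc(C45Oc6cc(OCc7ccccc7)cc(OCc7ccccc7)c6C(=O)C4O5)cc3O[C@@H]2COCc2ccccc2)ccc1OCc1ccccc1 | intermediate (not isolated)
20 | 5,7-bis(benzyloxy)-2-BD-3-hydroxy-4H-chromen-4-one | COc1cc([C@H]2Oc3ccc(-c4oc5cc(OCc6ccccc6)cc(OCc6ccccc6)c5c(=O)c4O)cc3O[C@@H]2COCc2ccccc2)ccc1OCc1ccccc1 | intermediate
21 | 2-[(2R,3R)-2-(4-hydroxy-3-methoxyphenyl)-3-(hydroxymethyl)-2,3-dihydro-1,4-benzodioxin-6-yl]-3,5,7-trihydroxy-4H-chromen-4-one | COc1cc([C@H]2Oc3ccc(-c4oc5cc(O)cc(O)c5c(=O)c4O)cc3O[C@@H]2CO)ccc1O | target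

## Count and risks

Total step count: 12. Longest linear sequence: 12 steps (1 to 21); 6, 10 and 14 enter as purchased compounds.

**Step 9 (key step).** The most likely failure is thermal ionisation of the Cα–O bond in the hot phenolic melt, with loss of the trans relation or of ring D. O-acylation followed by Pechmann-type closure to a coumarin, and a second condensation on the same phloroglucinol ring, are further possibilities. Fallback, from 9 back to 18: a Baker–Venkataraman sequence on a ring A ketone that is already benzylated. Acid 9 is esterified (EDC, DMAP, CH2Cl2) with the known ketone 1-[2,4-bis(benzyloxy)-6-hydroxyphenyl]ethanone F1 to give the aryl ester 2-acetyl-3,5-bis(benzyloxy)phenyl BD-carboxylate F2. LiN(SiMe3)2 in THF at −78 to 0 °C moves the acyl group from oxygen to the enolate carbon and gives the diketone 1-BD-3-[2,4-bis(benzyloxy)-6-hydroxyphenyl]propane-1,3-dione F3. Catalytic p-TsOH in toluene at 80 °C closes ring C by cyclodehydration to 18, bypassing steps 8 to 10; nothing is heated above 80 °C.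

**Step 5.** The para-alkoxyaryl epoxide may open with partial ionisation at Cα, so that inversion is incomplete. Attack at Cβ and alkylation through O3' are lesser risks. Fallback, from 5 back to 8, which uses the lability at Cα instead of fighting it: methanolysis of 5 (MeOH, catalytic pyridinium p-toluenesulfonate, 0 °C) opens the benzylic carbon and gives the methyl ether (2S)-3-(benzyloxy)-1-[4-(benzyloxy)-3-methoxyphenyl]-1-methoxypropan-2-ol F4, whose configuration at C1 does not matter. Mitsunobu reaction (PPh3, DIAD, THF) of its only hydroxyl with 3-hydroxy-4-(methoxymethoxy)benzaldehyde F5, made from 6 by selective 4-O-alkylation, forms the O3'–Cβ bond with inversion and gives the aryl ether 3-{[(2R)-1-(benzyloxy)-3-[4-(benzyloxy)-3-methoxyphenyl]-3-methoxypropan-2-yl]oxy}-4-(methoxymethoxy)benzaldehyde F6. p-TsOH in CH2Cl2 then removes the methoxymethyl group and ionises the benzylic methyl ether; the freed O4' captures the cation and should give the more stable trans ring, 8.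

**Step 3.** The Lewis acidic titanium alkoxide, or silica during purification, may open the electron-rich epoxy alcohol before it is isolated. Fallback, from 3 back to 5, with a metal-free oxidant at basic pH: benzylation of 3 (NaH, BnBr, THF) gives the allyl ether 1-(benzyloxy)-4-[(E)-3-(benzyloxy)prop-1-en-1-yl]-2-methoxybenzene F7. Shi epoxidation with the L-fructose-derived ketone (the enantiomer of the usual D-fructose-derived catalyst), KHSO5 and K2CO3 buffer near pH 10.5 in MeCN/dimethoxymethane/water at 0 °C, should then deliver 5 directly, since the D-series catalyst gives the opposite face on trans-β-substituted styrenes.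

**Step 6.** Activation of the hindered secondary alcohol may be slow; elimination, or participation of the neighbouring electron-rich aryl group with loss of clean inversion, may compete. Fallback, from 7 back to 8, by classical sulfonate displacement: selective acetylation of the phenol (Ac2O, aqueous NaHCO3/THF) gives 2-{[(1R,2S)-3-(benzyloxy)-1-[4-(benzyloxy)-3-methoxyphenyl]-2-hydroxypropyl]oxy}-5-formylphenyl acetate F8. Mesylation (MsCl, Et3N, CH2Cl2, 0 °C) gives (1R,2S)-1-(2-acetoxy-4-formylphenoxy)-3-(benzyloxy)-1-[4-(benzyloxy)-3-methoxyphenyl]propan-2-yl methanesulfonate F9. K2CO3 in MeOH removes the acetate, and the phenoxide displaces the mesylate 6-exo-tet with inversion to give 8.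

**Step 11.** Epoxidation of the electron-poor enone bond is slow, so oxidation of benzylic C–H bonds or of the electron-rich rings may compete, and the acid used for the opening may ionise Cα. Fallback, from 18 back to 20, without an electrophilic oxidant: deprotonation at C3 with LiN(iPr)2 (THF, −78 °C) and trapping with B(OMe)3 gives the boronate dimethyl [5,7-bis(benzyloxy)-2-BD-4-oxo-4H-chromen-3-yl]boronate F10, which is oxidised in the same flask with H2O2/AcOH to 20.

**Step 12.** Over-reduction is the risk: hydrogenolysis of the benzylic Cα–O bond of ring D, or saturation of C2=C3, before the last benzyl ether has gone. Fallback, from 20 directly to 21, by non-reductive cleavage: BCl3 with pentamethylbenzene as cation scavenger in CH2Cl2 at −78 °C removes benzyl ethers and spares aryl methyl ethers at that temperature; no new intermediate is made.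

## Further compounds

F1 | step 9 | 1-[2,4-bis(benzyloxy)-6-hydroxyphenyl]ethanone | CC(=O)c1c(O)cc(OCc2ccccc2)cc1OCc1ccccc1
F2 | step 9 | 2-acetyl-3,5-bis(benzyloxy)phenyl BD-carboxylate | COc1cc([C@H]2Oc3ccc(C(=O)Oc4cc(OCc5ccccc5)cc(OCc5ccccc5)c4C(C)=O)cc3O[C@@H]2COCc2ccccc2)ccc1OCc1ccccc1
F3 | step 9 | 1-BD-3-[2,4-bis(benzyloxy)-6-hydroxyphenyl]propane-1,3-dione | COc1cc([C@H]2Oc3ccc(C(=O)CC(=O)c4c(O)cc(OCc5ccccc5)cc4OCc4ccccc4)cc3O[C@@H]2COCc2ccccc2)ccc1OCc1ccccc1
F4 | step 5 | (2S)-3-(benzyloxy)-1-[4-(benzyloxy)-3-methoxyphenyl]-1-methoxypropan-2-ol (C1 epimers) | COc1cc(C(OC)[C@@H](O)COCc2ccccc2)ccc1OCc1ccccc1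
F5 | step 5 | 3-hydroxy-4-(methoxymethoxy)benzaldehyde | COCOc1ccc(C=O)cc1O
F6 | step 5 | 3-{[(2R)-1-(benzyloxy)-3-[4-(benzyloxy)-3-methoxyphenyl]-3-methoxypropan-2-yl]oxy}-4-(methoxymethoxy)benzaldehyde (C3 epimers) | COCOc1ccc(C=O)cc1O[C@@H](C(OC)c1ccc(OCc2ccccc2)c(OC)c1)COCc1ccccc1
F7 | step 3 | 1-(benzyloxy)-4-[(E)-3-(benzyloxy)prop-1-en-1-yl]-2-methoxybenzene | COc1cc(/C=C/COCc2ccccc2)ccc1OCc1ccccc1
F8 | step 6 | 2-{[(1R,2S)-3-(benzyloxy)-1-[4-(benzyloxy)-3-methoxyphenyl]-2-hydroxypropyl]oxy}-5-formylphenyl acetate | COc1cc([C@@H](Oc2ccc(C=O)cc2OC(C)=O)[C@@H](O)COCc2ccccc2)ccc1OCc1ccccc1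
F9 | step 6 | (1R,2S)-1-(2-acetoxy-4-formylphenoxy)-3-(benzyloxy)-1-[4-(benzyloxy)-3-methoxyphenyl]propan-2-yl methanesulfonate | COc1cc([C@@H](Oc2ccc(C=O)cc2OC(C)=O)[C@@H](OS(C)(=O)=O)COCc2ccccc2)ccc1OCc1ccccc1
F10 | step 11 | dimethyl [5,7-bis(benzyloxy)-2-BD-4-oxo-4H-chromen-3-yl]boronate | COc1cc([C@H]2Oc3ccc(-c4oc5cc(OCc6ccccc6)cc(OCc6ccccc6)c5c(=O)c4B(OC)OC)cc3O[C@@H]2COCc2ccccc2)ccc1OCc1ccccc1
F0 | step 12 | none | none
A1 | alternative 1 | methyl (2R,3R)-3-({[tert-butyl(dimethyl)silyl]oxy}methyl)-2-(4-hydroxy-3-methoxyphenyl)-2,3-dihydro-1,4-benzodioxine-6-carboxylate | COc1cc([C@H]2Oc3ccc(C(=O)OC)cc3O[C@@H]2CO[Si](C)(C)C(C)(C)C)ccc1O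
A2 | alternative 1 | methyl 3-{[(2S)-1-{[tert-butyl(dimethyl)silyl]oxy}-3-(4-hydroxy-3-methoxyphenyl)propan-2-yl]oxy}-4-hydroxybenzoate | COC(=O)c1ccc(O)c(O[C@@H](Cc2ccc(O)c(OC)c2)CO[Si](C)(C)C(C)(C)C)c1
A3 | alternative 1 | methyl 3-{[(2S)-1-{[tert-butyl(dimethyl)silyl]oxy}-3-(3-methoxy-4-oxocyclohexa-2,5-dien-1-ylidene)propan-2-yl]oxy}-4-hydroxybenzoate (para-quinone methide) | COC(=O)c1ccc(O)c(O[C@@H](C=C2C=CC(=O)C(OC)=C2)CO[Si](C)(C)C(C)(C)C)c1
A4 | alternative 2 | (2R,3R)-3-(hydroxymethyl)-2-[3-methoxy-4-(methoxymethoxy)phenyl]-2,3-dihydro-1,4-benzodioxine-6-carbaldehyde | COc1cc([C@H]2Oc3ccc(C=O)cc3O[C@@H]2CO)ccc1OCOC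
A5 | alternative 2 | 3-hydroxy-4-{(R)-[3-methoxy-4-(methoxymethoxy)phenyl][(2S)-oxiran-2-yl]methoxy}benzaldehyde | COCOc1ccc([C@@H](Oc2ccc(C=O)cc2O)[C@@H]2CO2)cc1OC
A6 | alternative 3 | 3-BD-1-[2,4,6-tris(benzyloxy)phenyl]prop-2-yn-1-one | COc1cc([C@H]2Oc3ccc(C#CC(=O)c4c(OCc5ccccc5)cc(OCc5ccccc5)cc4OCc4ccccc4)cc3O[C@@H]2COCc2ccccc2)ccc1OCc1ccccc1
A7 | alternative 3 | 1,3,5-tris(benzyloxy)-2-iodobenzene | Ic1c(OCc2ccccc2)cc(OCc2ccccc2)cc1OCc1ccccc1
A8 | alternative 3 | (2R,3R)-2-[4-(benzyloxy)-3-methoxyphenyl]-3-[(benzyloxy)methyl]-6-ethynyl-2,3-dihydro-1,4-benzodioxine | COc1cc([C@H]2Oc3ccc(C#C)cc3O[C@@H]2COCc2ccccc2)ccc1OCc1ccccc1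
A9 | alternative 3 | carbon monoxide | [C-]#[O+]
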